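## Retrosynthetic overview

1. The target is unmasked last by acidolysis of a tert-butyl ester and a triethylsilyl ether. Before that, the side-chain acid is C-acylated onto (R)-4-hydroxy-6-methyl-5,6-dihydro-2H-pyran-2-one (O-acylation, then O-to-C acyl shift).
2. Key disconnection: the bond between the carboxyl-bearing stereocentre and the (E)-alkene. It is made by nickel-catalysed stereoconvergent radical alkenylation of an α-bromo-β-silyloxy ester (both bromide epimers) with an (E)-alkenylzirconocene, and this step creates that stereocentre.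
3. Bromo ester: (S)-2-methylbutanoic acid and tert-butyl acetate (Claisen), Noyori hydrogenation (carbinol centre), one-pot dianion bromination/silylation.
4. Alkenyl partner: methyl 4-oxobutanoate by Wittig thioester olefination, copper-catalysed asymmetric methyl conjugate addition (methyl-bearing centre), Fukuyama reduction, Ohira–Bestmann alkynylation.
5. Ring order: the dihydropyranone is the only ring. It is closed first (Claisen condensation of methyl (R)-3-hydroxybutanoate with tert-butyl acetate, then lactonisation) and joined to the chain in the penultimate step.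

Assumption: the ligand enantiomer named in step 7 is taken to be the one that gives the configuration drawn; if a first run shows the opposite sense, the mirror-image ligand is used with nothing else changed. In step 10, the ligand enantiomer that gives 20 is used, as checked in a first run.

## Route

Step 1
Reactants: 1 methyl (R)-3-hydroxybutanoate; 2 tert-butyl acetate
Product: 4 tert-butyl (R)-5-hydroxy-3-oxohexanoate, via lithium enolate of tert-butyl acetate 3 (not isolated)
Conditions: 2 (3.3 equiv), LiN(i-Pr)2 (3.3 equiv), THF, −78 °C; 1, −78 to −30 °C; AcOH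
Reagents that add atoms: none
Why: Crossed Claisen condensation in which the excess enolate first deprotonates the hydroxyl and then acylates on the methyl ester, the product being protected as its β-keto ester enolate; the (R)-carbinol centre comes unchanged from 1.

Step 2
Reactants: 4 tert-butyl (R)-5-hydroxy-3-oxohexanoate
Product: 5 (R)-4-hydroxy-6-methyl-5,6-dihydro-2H-pyran-2-one
Conditions: TFA, CH2Cl2, 0 °C to rt
Reagents that add atoms: none
Why: Acid-mediated tert-butyl ester cleavage and lactonisation onto the δ-hydroxyl closes the only ring of the target as its stable enol tautomer without touching the stereocentre.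

Step 3
Reactants: 6 (S)-2-methylbutanoic acid; 2 tert-butyl acetate
Product: 9 tert-butyl (S)-4-methyl-3-oxohexanoate, via acyl imidazolide 7 (not isolated), via sodium enolate of tert-butyl acetate 8 (not isolated)
Conditions: 6, CDI, THF, rt; added to 8 [2 (3 equiv), NaN(SiMe3)2 (3 equiv), THF, −78 °C]; AcOH
Reagents that add atoms: none
Why: Claisen-type C-acylation of the sodium ester enolate by the acyl imidazolide (Masamune-type β-keto ester synthesis) at −78 °C, where the product is held as its sodium enolate, which stops over-addition, and the hindered α-stereocentre of 6 is not enolised.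

Step 4
Reactants: 9 tert-butyl (S)-4-methyl-3-oxohexanoate
Product: 10 tert-butyl (3S,4S)-3-hydroxy-4-methylhexanoate
Conditions: H2 (50 atm), RuCl2[(R)-BINAP] (0.5 mol %), MeOH, 30 °C
Reagents that add atoms: none
Why: Noyori asymmetric hydrogenation of a β-keto ester, in which the (R)-BINAP–ruthenium catalyst sets the (3S)-carbinol under catalyst control (the same spatial sense as (R)-3-hydroxybutanoate from acetoacetate) and overrides the weak Me/Et bias of the adjacent centre, which is not enolised under these near-neutral conditions.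

Step 5
Reactants: 10 tert-butyl (3S,4S)-3-hydroxy-4-methylhexanoate
Product: 13 tert-butyl (3R,4S)-2-bromo-4-methyl-3-(triethylsilyloxy)hexanoate (both C-2 epimers), via dilithium dianion 11 (not isolated), via lithium alkoxide of the bromohydrin 12 (not isolated)
Conditions: LiN(i-Pr)2 (2.1 equiv), THF, −78 to −30 °C; cannulated into BrCCl2CCl2Br, THF, −78 °C; TESOTf, −78 to −40 °C; aq. NaHCO3
Reagents that add atoms: 1,2-dibromo-1,1,2,2-tetrachloroethane, ClC(Cl)(Br)C(Cl)(Cl)Br; triethylsilyl trifluoromethanesulfonate, CC[Si](CC)(CC)OS(=O)(=O)C(F)(F)F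
Why: Fráter–Seebach-type dianion formation and electrophilic α-bromination, with silyl capping of the lithium alkoxide at low temperature to forestall Darzens epoxide closure; C-2 is deliberately left as a mixture because step 10 is stereoconvergent, and C-3 and C-4 are untouched.

Step 6
Reactants: 14 methyl 4-oxobutanoate
Product: 15 methyl (4E)-6-(ethylsulfanyl)-6-oxohex-4-enoate
Conditions: Ph3P=CHC(O)SEt, CH2Cl2, 40 °C
Reagents that add atoms: S-ethyl 2-(triphenyl-λ5-phosphanylidene)ethanethioate, CCSC(=O)C=P(c1ccccc1)(c1ccccc1)c1ccccc1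
Why: Wittig olefination with a stabilised ylide gives the (E)-α,β-unsaturated thioester selectively and leaves the methyl ester untouched.

Step 7
Reactants: 15 methyl (4E)-6-(ethylsulfanyl)-6-oxohex-4-enoate
Product: 16 methyl (4R)-6-(ethylsulfanyl)-4-methyl-6-oxohexanoate
Conditions: MeMgBr (1.2 equiv), CuBr·SMe2 (5 mol %), (R)-1-[(S)-2-(diphenylphosphino)ferrocenyl]ethyldicyclohexylphosphine (6 mol %), t-BuOMe, −75 °C; 1 M HCl
Reagents that add atoms: methylmagnesium bromide, C[Mg]Br
Why: Copper-catalysed asymmetric conjugate addition of a Grignard reagent to an α,β-unsaturated thioester, in which the chiral ferrocenyl diphosphine–copper complex delivers methyl to one face of the (E)-enethioate to set the (4R) centre, while the low temperature keeps MeMgBr off both acyl groups.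

Step 8
Reactants: 16 methyl (4R)-6-(ethylsulfanyl)-4-methyl-6-oxohexanoate
Product: 17 methyl (4R)-4-methyl-6-oxohexanoate
Conditions: Et3SiH, 10% Pd/C, CH2Cl2, rt
Reagents that add atoms: none
Why: Fukuyama reduction stops at the aldehyde and does not touch the methyl ester or the non-epimerisable β-stereocentre.

Step 9
Reactants: 17 methyl (4R)-4-methyl-6-oxohexanoate
Product: 18 methyl (4R)-4-methylhept-6-ynoate
Conditions: dimethyl (1-diazo-2-oxopropyl)phosphonate, K2CO3, MeOH, 0 °C to rt
Reagents that add atoms: dimethyl (1-diazo-2-oxopropyl)phosphonate, COP(=O)(OC)C(=[N+]=[N-])C(C)=O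
Why: Ohira–Bestmann (Seyferth–Gilbert) homologation converts the aldehyde into the terminal alkyne under mild K2CO3/MeOH conditions that match the methyl ester.

Step 10
Reactants: 18 methyl (4R)-4-methylhept-6-ynoate; 13 tert-butyl (3R,4S)-2-bromo-4-methyl-3-(triethylsilyloxy)hexanoate (both C-2 epimers)
Product: 20 1-tert-butyl 9-methyl (2R,3E,6R)-6-methyl-2-[(1R,2S)-2-methyl-1-(triethylsilyloxy)butyl]non-3-enedioate, via alkenylzirconocene chloride 19 (not isolated)
Conditions: 18 (1.4 equiv), Cp2Zr(H)Cl, THF, rt; then 13, NiCl2·glyme (5 mol %), 2,2'-methylenebis[cis-4,5-diphenyl-2-oxazoline] (6.5 mol %, the enantiomer that delivers the (2R) centre), DME/THF, 10 °C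
Reagents that add atoms: none
Why: Proposed new method: extension of the nickel/bis(oxazoline)-catalysed stereoconvergent Negishi-type alkenylation of racemic α-bromo ketones with alkenylzirconocenes (and of the related nickel-catalysed couplings of racemic α-bromo esters with alkenylsilanes) to a β-silyloxy α-bromo ester — a monovalent nickel species abstracts bromine from either C-2 epimer of 13 to give one planar α-ester radical, which is captured by the chiral alkenyl–nickel complex and released by fast reductive elimination from trivalent nickel, so the ligand fixes the new (2R) centre, the (E)-geometry from syn-hydrozirconation is retained and the base-free medium prevents conjugation of the β,γ-unsaturated ester.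

Step 11
Reactants: 20 1-tert-butyl 9-methyl (2R,3E,6R)-6-methyl-2-[(1R,2S)-2-methyl-1-(triethylsilyloxy)butyl]non-3-enedioate
Product: 21 (4R,6E,8R,9R,10S)-8-(tert-butoxycarbonyl)-4,10-dimethyl-9-(triethylsilyloxy)dodec-6-enoic acid
Conditions: Me3SnOH, ClCH2CH2Cl, 75 °C; 1 M HCl wash
Reagents that add atoms: trimethyltin hydroxide, C[Sn](C)(C)O
Why: Me3SnOH-mediated hydrolysis is selective for the unhindered methyl ester over the tert-butyl ester and, being essentially neutral, neither epimerises nor conjugates the β,γ-unsaturated ester nor cleaves the silyl ether.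

Step 12
Reactants: 21 (4R,6E,8R,9R,10S)-8-(tert-butoxycarbonyl)-4,10-dimethyl-9-(triethylsilyloxy)dodec-6-enoic acid; 5 (R)-4-hydroxy-6-methyl-5,6-dihydro-2H-pyran-2-one
Product: 23 tert-butyl (2R,3E,6R)-9-[(6R)-4-hydroxy-6-methyl-2-oxo-5,6-dihydro-2H-pyran-3-yl]-6-methyl-2-[(1R,2S)-2-methyl-1-(triethylsilyloxy)butyl]-9-oxonon-3-enoate, via enol ester 22 (not isolated)
Conditions: DCC, DMAP, CH2Cl2, 0 °C to rt
Reagents that add atoms: none
Why: Steglich-type O-acylation of the acidic pyranone enol followed by DMAP-mediated O-to-C acyl migration (Fries-type rearrangement) gives the thermodynamically favoured chelated 3-acyl tricarbonyl, while the silyl ether blocks competing esterification of the secondary alcohol.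

Step 13
Reactants: 23 tert-butyl (2R,3E,6R)-9-[(6R)-4-hydroxy-6-methyl-2-oxo-5,6-dihydro-2H-pyran-3-yl]-6-methyl-2-[(1R,2S)-2-methyl-1-(triethylsilyloxy)butyl]-9-oxonon-3-enoate
Product: 24 (2R,3E,6R)-9-[(6R)-4-hydroxy-6-methyl-2-oxo-5,6-dihydro-2H-pyran-3-yl]-2-[(1R,2S)-1-hydroxy-2-methylbutyl]-6-methyl-9-oxonon-3-enoic acid
Conditions: TFA/CH2Cl2/H2O (10:10:1), 0 °C to rt
Reagents that add atoms: none
Why: Acidolysis removes the tert-butyl ester and the triethylsilyl ether in one operation under conditions to which the acylpyranone, the (E)-alkene and the α-stereocentre of the β,γ-unsaturated acid are stable.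

## Compound list

1 | methyl (R)-3-hydroxybutanoate | C[C@@H](O)CC(=O)OC | starting material
2 | tert-butyl acetate | CC(=O)OC(C)(C)C | starting material
3 | lithium enolate of tert-butyl acetate (not isolated) | [Li+].C=C([O-])OC(C)(C)C | intermediate
4 | tert-butyl (R)-5-hydroxy-3-oxohexanoate | C[C@@H](O)CC(=O)CC(=O)OC(C)(C)C | intermediate
5 | (R)-4-hydroxy-6-methyl-5,6-dihydro-2H-pyran-2-one | C[C@@H]1CC(O)=CC(=O)O1 | intermediate
6 | (S)-2-methylbutanoic acid | CC[C@H](C)C(=O)O | starting material
7 | (S)-1-(1H-imidazol-1-yl)-2-methylbutan-1-one (not isolated) | CC[C@H](C)C(=O)n1ccnc1 | intermediate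
8 | sodium enolate of tert-butyl acetate (not isolated) | [Na+].C=C([O-])OC(C)(C)C | intermediate
9 | tert-butyl (S)-4-methyl-3-oxohexanoate | CC[C@H](C)C(=O)CC(=O)OC(C)(C)C | intermediate
10 | tert-butyl (3S,4S)-3-hydroxy-4-methylhexanoate | CC[C@H](C)[C@@H](O)CC(=O)OC(C)(C)C | intermediate
11 | dilithium dianion (alkoxide ester enolate) of 10 (not isolated) | [Li+].[Li+].CC[C@H](C)[C@@H]([O-])C=C([O-])OC(C)(C)C | intermediate
12 | lithium (3R,4S)-2-bromo-1-tert-butoxy-4-methyl-1-oxohexan-3-olate, both C-2 epimers (not isolated) | [Li+].CC[C@H](C)[C@@H]([O-])C(Br)C(=O)OC(C)(C)C | intermediate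
13 | tert-butyl (3R,4S)-2-bromo-4-methyl-3-(triethylsilyloxy)hexanoate, both C-2 epimers | CC[C@H](C)[C@@H](O[Si](CC)(CC)CC)C(Br)C(=O)OC(C)(C)C | intermediate
14 | methyl 4-oxobutanoate | COC(=O)CCC=O | starting material
15 | methyl (4E)-6-(ethylsulfanyl)-6-oxohex-4-enoate | CCSC(=O)/C=C/CCC(=O)OC | intermediate
16 | methyl (4R)-6-(ethylsulfanyl)-4-methyl-6-oxohexanoate | CCSC(=O)C[C@H](C)CCC(=O)OC | intermediate
17 | methyl (4R)-4-methyl-6-oxohexanoate | O=CC[C@H](C)CCC(=O)OC | intermediate
18 | methyl (4R)-4-methylhept-6-ynoate | C#CC[C@H](C)CCC(=O)OC | intermediate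
19 | chlorobis(cyclopentadienyl)[(1E,4R)-7-methoxy-4-methyl-7-oxohept-1-en-1-yl]zirconium (not isolated) | COC(=O)CC[C@@H](C)C/C=C/[Zr](Cl)(C1C=CC=C1)C1C=CC=C1 | intermediate
20 | 1-tert-butyl 9-methyl (2R,3E,6R)-6-methyl-2-[(1R,2S)-2-methyl-1-(triethylsilyloxy)butyl]non-3-enedioate | CC[C@H](C)[C@@H](O[Si](CC)(CC)CC)[C@@H](/C=C/C[C@H](C)CCC(=O)OC)C(=O)OC(C)(C)C | intermediate
21 | (4R,6E,8R,9R,10S)-8-(tert-butoxycarbonyl)-4,10-dimethyl-9-(triethylsilyloxy)dodec-6-enoic acid | CC[C@H](C)[C@@H](O[Si](CC)(CC)CC)[C@@H](/C=C/C[C@H](C)CCC(=O)O)C(=O)OC(C)(C)C | intermediate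
22 | (6R)-6-methyl-2-oxo-5,6-dihydro-2H-pyran-4-yl (4R,6E,8R,9R,10S)-8-(tert-butoxycarbonyl)-4,10-dimethyl-9-(triethylsilyloxy)dodec-6-enoate (not isolated) | CC[C@H](C)[C@@H](O[Si](CC)(CC)CC)[C@@H](/C=C/C[C@H](C)CCC(=O)OC1=CC(=O)O[C@H](C)C1)C(=O)OC(C)(C)C | intermediate
23 | tert-butyl (2R,3E,6R)-9-[(6R)-4-hydroxy-6-methyl-2-oxo-5,6-dihydro-2H-pyran-3-yl]-6-methyl-2-[(1R,2S)-2-methyl-1-(triethylsilyloxy)butyl]-9-oxonon-3-enoate | CC[C@H](C)[C@@H](O[Si](CC)(CC)CC)[C@@H](/C=C/C[C@H](C)CCC(=O)C1=C(O)C[C@@H](C)OC1=O)C(=O)OC(C)(C)C | intermediate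
24 | (2R,3E,6R)-9-[(6R)-4-hydroxy-6-methyl-2-oxo-5,6-dihydro-2H-pyran-3-yl]-2-[(1R,2S)-1-hydroxy-2-methylbutyl]-6-methyl-9-oxonon-3-enoic acid | CC[C@H](C)[C@@H](O)[C@@H](/C=C/C[C@H](C)CCC(=O)C1=C(O)C[C@@H](C)OC1=O)C(=O)O | target

## Step count and risks

Total steps: 13. Longest linear sequence: 8 (steps 6 to 13).

Steps most likely to fail:

**Step 10.** The radical is secondary and flanked by a branched silyloxy carbon, the chiral ligand may be mismatched with the existing stereocentres, and β-silyloxy elimination can compete. The fallback sets out from 18 and comes back at 20. The alkenylzirconocene 19 made from 18 is coupled under achiral NiCl2·glyme/2,2'-bipyridine catalysis with tert-butyl bromoacetate, an unhindered primary radical precursor, to give 1-tert-butyl 9-methyl (3E,6R)-6-methylnon-3-enedioate F1, so the radical step keeps the same bond but no longer has to create a stereocentre. (S)-2-Methylbutan-1-ol is oxidised (TEMPO, PhI(OAc)2) to (S)-2-methylbutanal F2. F1 is enolised at its doubly activated C-2 with a chiral 2-bromo-4,5-diphenyl-1,3-bis(arylsulfonyl)-1,3,2-diazaborolidine and Et3N and added to F2 in a reagent-controlled anti-aldol reaction to give 1-tert-butyl 9-methyl (2R,3E,6R)-2-[(1R,2S)-1-hydroxy-2-methylbutyl]-6-methylnon-3-enedioate F3. TESOTf/2,6-lutidine converts F3 into 20.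

**Step 5.** Proton transfer between product and dianion can give dibromide plus starting ester, and the bromo alkoxide can close to the epoxide before it is silylated. The fallback sets out from 10 and comes back at 13. 10 is silylated first (TESOTf, 2,6-lutidine) to tert-butyl (3S,4S)-4-methyl-3-(triethylsilyloxy)hexanoate F4. F4 is deprotonated with in situ silyl trapping (LiN(SiMe3)2, Me3SiCl, THF, −78 °C) to the silyl ketene acetal [(3R,4S)-1-tert-butoxy-4-methyl-3-(triethylsilyloxy)hex-1-en-1-yl]oxy(trimethyl)silane F5. Bromination of F5 with NBS at −78 °C gives 13 with neither a free alkoxide nor an enolate present.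

**Step 12.** The O-to-C acyl shift can stall at the enol ester, and N-acylurea formation competes. The fallback sets out from 21 and comes back at 23; it builds the ring onto the side chain instead of acylating the finished ring. 21 is condensed with Meldrum's acid (DCC, DMAP) to tert-butyl (2R,3E,6R)-9-(2,2-dimethyl-4,6-dioxo-1,3-dioxan-5-ylidene)-9-hydroxy-6-methyl-2-[(1R,2S)-2-methyl-1-(triethylsilyloxy)butyl]non-3-enoate F6. Heating F6 with 1 in toluene gives the β-keto ester 1-tert-butyl 11-[(2R)-4-methoxy-4-oxobutan-2-yl] (2R,3E,6R)-6-methyl-2-[(1R,2S)-2-methyl-1-(triethylsilyloxy)butyl]-9-oxoundec-3-enedioate F7. Dieckmann cyclisation of F7 with KOt-Bu (1.05 equiv, THF, 0 °C) closes the 3-acyl-4-hydroxydihydropyranone and gives 23.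

## Further compounds

F1 | step 10 | 1-tert-butyl 9-methyl (3E,6R)-6-methylnon-3-enedioate | COC(=O)CC[C@@H](C)C/C=C/CC(=O)OC(C)(C)C
F2 | step 10 | (S)-2-methylbutanal | CC[C@H](C)C=O
F3 | step 10 | 1-tert-butyl 9-methyl (2R,3E,6R)-2-[(1R,2S)-1-hydroxy-2-methylbutyl]-6-methylnon-3-enedioate | CC[C@H](C)[C@@H](O)[C@@H](/C=C/C[C@H](C)CCC(=O)OC)C(=O)OC(C)(C)C
F4 | step 5 | tert-butyl (3S,4S)-4-methyl-3-(triethylsilyloxy)hexanoate | CC[C@H](C)[C@@H](O[Si](CC)(CC)CC)CC(=O)OC(C)(C)C
F5 | step 5 | [(3R,4S)-1-tert-butoxy-4-methyl-3-(triethylsilyloxy)hex-1-en-1-yl]oxy(trimethyl)silane | CC[C@H](C)[C@@H](O[Si](CC)(CC)CC)C=C(O[Si](C)(C)C)OC(C)(C)C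
F6 | step 12 | tert-butyl (2R,3E,6R)-9-(2,2-dimethyl-4,6-dioxo-1,3-dioxan-5-ylidene)-9-hydroxy-6-methyl-2-[(1R,2S)-2-methyl-1-(triethylsilyloxy)butyl]non-3-enoate | CC[C@H](C)[C@@H](O[Si](CC)(CC)CC)[C@@H](/C=C/C[C@H](C)CCC(O)=C1C(=O)OC(C)(C)OC1=O)C(=O)OC(C)(C)C
F7 | step 12 | 1-tert-butyl 11-[(2R)-4-methoxy-4-oxobutan-2-yl] (2R,3E,6R)-6-methyl-2-[(1R,2S)-2-methyl-1-(triethylsilyloxy)butyl]-9-oxoundec-3-enedioate | CC[C@H](C)[C@@H](O[Si](CC)(CC)CC)[C@@H](/C=C/C[C@H](C)CCC(=O)CC(=O)O[C@H](C)CC(=O)OC)C(=O)OC(C)(C)C
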